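**Retrosynthetic overview**
1. Last bond: C8–CH(iPr), by catalyst-controlled Friedel–Crafts/Michael addition of (S)-strobopinin 21 to the isobutylidene triketone made in situ from 11 and 2-methylpropanal.
2. Triketone ring 11: one-carbon ring expansion (1,2-shift) of cyclopentanetrione 4 with tert-butyl diazoacetate; the ester then steers O-methylation and is removed.
3. Five-membered ring 4: double Claisen of 2-methylpentan-3-one with dimethyl oxalate.
4. Flavanone 21: pyranone ring first (asymmetric vinylogous aldol sets C2, amide-acetal annulation), then ring A by lateral acylation/Dieckmann, which fixes the 6-methyl regiochemistry.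
5. Ring order: cyclopentenedione → six-membered triketone; dihydropyranone → benzo ring A; the two halves are joined last.

Assumption: enolisable di- and triketones are written in one tautomer; the target is drawn in the tautomer of the given SMILES (C2 = S, methine = R in that tautomer).

**Step 1**
Reactants: 1 2-methylpentan-3-one; 2 dimethyl oxalate
Product: 4 4-hydroxy-2,2,5-trimethylcyclopent-4-ene-1,3-dione (enol of 3,3,5-trimethylcyclopentane-1,2,4-trione), via dioxo ester 3 (not isolated)
Conditions: KOtBu (2.5 equiv), THF, 0 → 60 °C; then 2 M HCl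
Reagents that add atoms: none
Why: Crossed Claisen at the ketone CH2, then Dieckmann closure of the isopropyl CH onto the second ester; the stabilised vinylogous-acid anion of 4 drives formation of the quaternary carbon.

**Step 2**
Reactants: 4 4-hydroxy-2,2,5-trimethylcyclopent-4-ene-1,3-dione; 5 tert-butyl diazoacetate
Product: 8 tert-butyl 2,4-dihydroxy-3,3,5-trimethyl-6-oxocyclohexa-1,4-diene-1-carboxylate, via silyl ether 6 (not isolated), via silyl enol ether 7 (not isolated)
Conditions: TMSCl, Et3N, hexane, rt, filter; then 5 (1.3 equiv), Sc(OTf)3 (10 mol %), CH2Cl2, −20 °C → rt; aq. citric acid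
Reagents that add atoms: none
Why: Proposed new method: Lewis-acid-catalysed one-carbon ring expansion of an enolised cyclic vicinal tricarbonyl. Sc(OTf)3 activates the only ketone-type carbonyl (flanked by CMe2 and the silyloxy-alkene carbon), the diazo carbon adds, and N2 loss is coupled to 1,2-shift of the planar sp2 (enolised acyl) carbon rather than the hindered, acyl-bearing quaternary carbon. The new CH(CO2tBu) carbon therefore lands between two oxygenated carbons, giving the 1,3,5-trione. Closest known type: Tiffeneau–Demjanov/diazo-ester ring expansion of cycloalkanones and the acyl-shift homologation of vicinal di- and triketones by diazoalkanes.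

**Step 3**
Reactants: 8 tert-butyl 2,4-dihydroxy-3,3,5-trimethyl-6-oxocyclohexa-1,4-diene-1-carboxylate
Product: 9 tert-butyl 2-hydroxy-4-methoxy-3,3,5-trimethyl-6-oxocyclohexa-1,4-diene-1-carboxylate
Conditions: TMSCHN2 (1.1 equiv), MeOH/toluene 1:4, 0 °C
Reagents that add atoms: trimethylsilyldiazomethane, C[Si](C)(C)C=[N+]=[N-]
Why: Diazomethane-type O-methylation hits only the free vinylogous-acid OH at C4; the C2–OH is locked in a hydrogen bond to the ester carbonyl, as in para-O-methylation of acylphloroglucinols and acylfilicinic acids.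

**Step 4**
Reactants: 9 tert-butyl 2-hydroxy-4-methoxy-3,3,5-trimethyl-6-oxocyclohexa-1,4-diene-1-carboxylate
Product: 11 5-methoxy-4,6,6-trimethylcyclohex-4-ene-1,3-dione, via keto acid 10 (not isolated)
Conditions: TFA/CH2Cl2 1:4, 0 °C → rt; then toluene, 50 °C
Reagents that add atoms: none
Why: Anhydrous acidolysis of the tert-butyl ester and spontaneous decarboxylation of the β,β′-diketo acid; the enol methyl ether survives water-free acid.

**Step 5**
Reactants: 12 methyl acetoacetate
Product: 13 1-methoxy-1,3-bis(trimethylsilyloxy)buta-1,3-diene (Chan's diene)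
Conditions: TMSOTf (2.1 equiv), Et3N (2.4 equiv), Et2O, 0 °C → rt; distil
Reagents that add atoms: trimethylsilyl trifluoromethanesulfonate, C[Si](C)(C)OS(=O)(=O)C(F)(F)F
Why: Double soft enolisation and O-silylation of the β-keto ester.

**Step 6**
Reactants: 13 1-methoxy-1,3-bis(trimethylsilyloxy)buta-1,3-diene; 14 benzaldehyde
Product: 16 methyl (5S)-5-hydroxy-3-oxo-5-phenylpentanoate, via silylated aldol adduct 15 (not isolated)
Conditions: Ti(OiPr)4 (8 mol %), (S)-BINOL (8 mol %), 4 Å MS, THF, −78 °C → rt; then TFA, THF/H2O, 0 °C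
Reagents that add atoms: none
Why: Ti–BINOL-catalysed vinylogous Mukaiyama aldol; the (S)-BINOL complex directs the diene terminus to the Si face of the aldehyde, giving the (S)-carbinol that becomes C2 of the flavanone.

**Step 7**
Reactants: 16 methyl (5S)-5-hydroxy-3-oxo-5-phenylpentanoate
Product: 18 methyl (2S)-6-methyl-4-oxo-2-phenyl-3,4-dihydro-2H-pyran-5-carboxylate, via enaminone 17 (not isolated)
Conditions: MeC(OMe)2NMe2 (1.5 equiv), toluene, rt; then TFA (2 equiv), CH2Cl2, 0 °C → rt
Reagents that add atoms: N,N-dimethylacetamide dimethyl acetal, COC(C)(OC)N(C)C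
Why: Amide-acetal condensation at the active methylene, then 6-endo oxa-Michael addition–elimination of the carbinol oxygen (dihydropyranone annulation); the carbinol C–O bond is not broken, so C2 is retained.

**Step 8**
Reactants: 18 methyl (2S)-6-methyl-4-oxo-2-phenyl-3,4-dihydro-2H-pyran-5-carboxylate; 19 N-methoxy-N-methylpropanamide
Product: 20 methyl (2S)-4-oxo-6-(2-oxobutyl)-2-phenyl-3,4-dihydro-2H-pyran-5-carboxylate
Conditions: LDA (1.05 equiv), THF, −78 → −40 °C; then 19, −78 → −20 °C; AcOH
Reagents that add atoms: none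
Why: Lateral (vinylogous) deprotonation of the 6-methyl, which is γ to both ketone and ester, gives the extended dienolate; Weinreb acylation at its terminal carbon stops at the ketone through the chelated tetrahedral intermediate.

**Step 9**
Reactants: 20 methyl (2S)-4-oxo-6-(2-oxobutyl)-2-phenyl-3,4-dihydro-2H-pyran-5-carboxylate
Product: 21 (2S)-5,7-dihydroxy-6-methyl-2-phenylchroman-4-one ((S)-strobopinin)
Conditions: LiHMDS (2.3 equiv), THF, −78 → −20 °C; 1 M HCl
Reagents that add atoms: none
Why: Dianion Dieckmann (intramolecular Claisen) of the ethyl-ketone α-carbon onto the neighbouring ester, then aromatisation by tautomerisation. Because O1 is already in the pyranone, only the 6-methyl isomer can form, and C2 is untouched at low temperature.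

**Step 10**
Reactants: 11 5-methoxy-4,6,6-trimethylcyclohex-4-ene-1,3-dione; 22 2-methylpropanal; 21 (2S)-5,7-dihydroxy-6-methyl-2-phenylchroman-4-one
Product: 24 (2S)-5,7-dihydroxy-8-[(1R)-1-(2-hydroxy-4-methoxy-3,3,5-trimethyl-6-oxocyclohexa-1,4-dien-1-yl)-2-methylpropyl]-6-methyl-2-phenylchroman-4-one, via isobutylidene triketone 23 (not isolated)
Conditions: 22 (2 equiv), TRIP (10 mol %, whichever enantiomer leads to the (R)-methine), 5 Å MS, toluene, 40 °C; excess 22 stripped; then 21, CH2Cl2/toluene, −20 °C
Reagents that add atoms: none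
Why: Proposed new method: chiral phosphoric acid-catalysed Knoevenagel condensation followed by enantioface-selective Friedel–Crafts conjugate addition of C8 (the only free ring position) to the exocyclic CH(iPr) terminus. The catalyst bridges the 7-OH (P=O···H–O) and the enone carbonyl (P–OH···O=C), and its 2,4,6-triisopropylphenyl walls expose one face. The sense of induction, to be established on the first run, rests on the catalyst, since C2 is too remote to bias the outcome. Closest known type: phosphoric-acid-catalysed Friedel–Crafts additions of phenols to ortho-quinone methides and enones, and the racemic Knoevenagel/Michael assembly of acylphloroglucinol–triketone adducts.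

**Compound list**
1 | 2-methylpentan-3-one | CCC(=O)C(C)C | starting material
2 | dimethyl oxalate | COC(=O)C(=O)OC | starting material
3 | methyl 3,5-dimethyl-2,4-dioxohexanoate | COC(=O)C(=O)C(C)C(=O)C(C)C | intermediate
4 | 4-hydroxy-2,2,5-trimethylcyclopent-4-ene-1,3-dione | CC1=C(O)C(=O)C(C)(C)C1=O | intermediate
5 | tert-butyl diazoacetate | CC(C)(C)OC(=O)C=[N+]=[N-] | starting material
6 | 2,2,5-trimethyl-4-(trimethylsilyloxy)cyclopent-4-ene-1,3-dione | CC1=C(O[Si](C)(C)C)C(=O)C(C)(C)C1=O | intermediate
7 | tert-butyl 3,3,5-trimethyl-2,4-dioxo-6-(trimethylsilyloxy)cyclohex-5-ene-1-carboxylate | CC(C)(C)OC(=O)C1C(=O)C(C)(C)C(=O)C(C)=C1O[Si](C)(C)C | intermediate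
8 | tert-butyl 2,4-dihydroxy-3,3,5-trimethyl-6-oxocyclohexa-1,4-diene-1-carboxylate | CC(C)(C)OC(=O)C1=C(O)C(C)(C)C(O)=C(C)C1=O | intermediate
9 | tert-butyl 2-hydroxy-4-methoxy-3,3,5-trimethyl-6-oxocyclohexa-1,4-diene-1-carboxylate | CC(C)(C)OC(=O)C1=C(O)C(C)(C)C(OC)=C(C)C1=O | intermediate
10 | 2-hydroxy-4-methoxy-3,3,5-trimethyl-6-oxocyclohexa-1,4-diene-1-carboxylic acid | OC(=O)C1=C(O)C(C)(C)C(OC)=C(C)C1=O | intermediate
11 | 5-methoxy-4,6,6-trimethylcyclohex-4-ene-1,3-dione | COC1=C(C)C(=O)CC(=O)C1(C)C | intermediate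
12 | methyl acetoacetate | COC(=O)CC(C)=O | starting material
13 | 1-methoxy-1,3-bis(trimethylsilyloxy)buta-1,3-diene | COC(=CC(=C)O[Si](C)(C)C)O[Si](C)(C)C | intermediate
14 | benzaldehyde | O=Cc1ccccc1 | starting material
15 | methyl (5S)-5-phenyl-3,5-bis(trimethylsilyloxy)pent-2-enoate | COC(=O)C=C(C[C@H](O[Si](C)(C)C)c1ccccc1)O[Si](C)(C)C | intermediate
16 | methyl (5S)-5-hydroxy-3-oxo-5-phenylpentanoate | COC(=O)CC(=O)C[C@H](O)c1ccccc1 | intermediate
17 | methyl (5S)-2-[1-(dimethylamino)ethylidene]-5-hydroxy-3-oxo-5-phenylpentanoate | COC(=O)C(=C(C)N(C)C)C(=O)C[C@H](O)c1ccccc1 | intermediate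
18 | methyl (2S)-6-methyl-4-oxo-2-phenyl-3,4-dihydro-2H-pyran-5-carboxylate | COC(=O)C1=C(C)O[C@H](c2ccccc2)CC1=O | intermediate
19 | N-methoxy-N-methylpropanamide | CCC(=O)N(C)OC | starting material
20 | methyl (2S)-4-oxo-6-(2-oxobutyl)-2-phenyl-3,4-dihydro-2H-pyran-5-carboxylate | COC(=O)C1=C(CC(=O)CC)O[C@H](c2ccccc2)CC1=O | intermediate
21 | (2S)-5,7-dihydroxy-6-methyl-2-phenylchroman-4-one | Cc1c(O)cc2O[C@H](c3ccccc3)CC(=O)c2c1O | intermediate
22 | 2-methylpropanal | CC(C)C=O | starting material
23 | 5-methoxy-4,6,6-trimethyl-2-(2-methylpropylidene)cyclohex-4-ene-1,3-dione | COC1=C(C)C(=O)C(=CC(C)C)C(=O)C1(C)C | intermediate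
24 | (2S)-5,7-dihydroxy-8-[(1R)-1-(2-hydroxy-4-methoxy-3,3,5-trimethyl-6-oxocyclohexa-1,4-dien-1-yl)-2-methylpropyl]-6-methyl-2-phenylchroman-4-one | COC1=C(C)C(=O)C([C@@H](c2c(O)c(C)c(O)c3c2O[C@H](c2ccccc2)CC3=O)C(C)C)=C(O)C1(C)C | target

**Step count**
Total steps: 10. Longest linear sequence: 6 (steps 5, 6, 7, 8, 9, 10); the triketone branch is steps 1–4.

**Steps most likely to fail**

Step 2 (proposed new ring expansion). The risks are glycidic-ester formation and migration of the wrong carbon. The fallback sets out from 4 and returns at 8, and separates addition from rearrangement using known reactions. Compound 4 is silylated (TBSCl, imidazole) to 4-(tert-butyldimethylsilyloxy)-2,2,5-trimethylcyclopent-4-ene-1,3-dione F1. Lithiated 5 (LDA, THF, −78 °C) adds to the ketone to give the tertiary diazo carbinol tert-butyl 2-[2-(tert-butyldimethylsilyloxy)-1-hydroxy-3,5,5-trimethyl-4-oxocyclopent-2-en-1-yl]-2-diazoacetate F2. Rh2(OAc)4 (1 mol %, CH2Cl2) then converts F2 through the metal carbenoid 1,2-shift into tert-butyl 6-(tert-butyldimethylsilyloxy)-3,3,5-trimethyl-2,4-dioxocyclohex-5-ene-1-carboxylate F3, and aqueous HCl/THF desilylates F3 to 8.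

Step 9 (dianion Dieckmann). The second deprotonation may occur at C3 of the pyranone, which leads to ring opening and loss of ee. The fallback sets out from 18 and returns at 21, and moves the ring closure onto a doubly activated carbon so that no strong base is needed. The dienolate of 18 is acylated with the imidazolide of mono-tert-butyl methylmalonate to give methyl (2S)-6-(4-tert-butoxy-3-methyl-2,4-dioxobutyl)-4-oxo-2-phenyl-3,4-dihydro-2H-pyran-5-carboxylate F4. DBU in MeCN at 0 °C closes F4 through its β-keto-ester carbon to tert-butyl (2S)-6-methyl-4,5,7-trioxo-2-phenyl-3,4,5,6,7,8-hexahydro-2H-chromene-6-carboxylate F5 (mixture at C6). TFA then cleaves the tert-butyl ester and decarboxylation aromatises the ring to 21.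

Step 10 (proposed new asymmetric coupling). The catalyst may give low facial control or slow turnover. The fallback sets out from 11, 22 and 21 and returns at 24, and replaces catalyst control by separation. Compound 23 is made with catalytic L-proline in CH2Cl2 and filtered through silica, then combined with 21 under the established uncatalysed Knoevenagel/Michael conditions (CH2Cl2, rt). This gives 24 together with its methine epimer (2S)-5,7-dihydroxy-8-[(1S)-1-(2-hydroxy-4-methoxy-3,3,5-trimethyl-6-oxocyclohexa-1,4-dien-1-yl)-2-methylpropyl]-6-methyl-2-phenylchroman-4-one F6. The two are diastereomers, separated by preparative HPLC; F6 is recycled by thermal retro-Michael/re-addition.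

**Further compounds**
F1 | step 2 | 4-(tert-butyldimethylsilyloxy)-2,2,5-trimethylcyclopent-4-ene-1,3-dione | CC1=C(O[Si](C)(C)C(C)(C)C)C(=O)C(C)(C)C1=O
F2 | step 2 | tert-butyl 2-[2-(tert-butyldimethylsilyloxy)-1-hydroxy-3,5,5-trimethyl-4-oxocyclopent-2-en-1-yl]-2-diazoacetate (racemic) | CC1=C(O[Si](C)(C)C(C)(C)C)C(O)(C(=[N+]=[N-])C(=O)OC(C)(C)C)C(C)(C)C1=O
F3 | step 2 | tert-butyl 6-(tert-butyldimethylsilyloxy)-3,3,5-trimethyl-2,4-dioxocyclohex-5-ene-1-carboxylate | CC(C)(C)OC(=O)C1C(=O)C(C)(C)C(=O)C(C)=C1O[Si](C)(C)C(C)(C)C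
F4 | step 9 | methyl (2S)-6-(4-tert-butoxy-3-methyl-2,4-dioxobutyl)-4-oxo-2-phenyl-3,4-dihydro-2H-pyran-5-carboxylate | COC(=O)C1=C(CC(=O)C(C)C(=O)OC(C)(C)C)O[C@H](c2ccccc2)CC1=O
F5 | step 9 | tert-butyl (2S)-6-methyl-4,5,7-trioxo-2-phenyl-3,4,5,6,7,8-hexahydro-2H-chromene-6-carboxylate | CC(C)(C)OC(=O)C1(C)C(=O)CC2=C(C1=O)C(=O)C[C@@H](c1ccccc1)O2
F6 | step 10 | (2S)-5,7-dihydroxy-8-[(1S)-1-(2-hydroxy-4-methoxy-3,3,5-trimethyl-6-oxocyclohexa-1,4-dien-1-yl)-2-methylpropyl]-6-methyl-2-phenylchroman-4-one | COC1=C(C)C(=O)C([C@H](c2c(O)c(C)c(O)c3c2O[C@H](c2ccccc2)CC3=O)C(C)C)=C(O)C1(C)C
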